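**Retrosynthetic overview**
1. The target is a (4β→8) dimer carrying a 4-hydroxybenzoate on the lower 3-oxygen. The last operations are desilylation of the lower 3-O, esterification with 4-benzyloxybenzoic acid and hydrogenolysis of ten benzyl ethers.
2. Key disconnection is C4–C4a of the upper unit. C4 of ring C is bonded to C4a of ring A and to C8 of ring D, and C8 is flanked ortho/para by O1 (ring F), 7-O and 5-O, so a cation at C4 is strongly stabilised. Ring C is therefore closed last, by Friedel–Crafts attack of ring A (a tethered 3,5-dibenzyloxyphenyl ether) on that cation, generated from an open-chain C4 carbinol of either configuration.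
3. The carbinol (C4–C8 bond) comes from C8-lithiated, protected (+)-catechin (rings D, F, E ready-made) and a (2S,3R)-2-benzyloxy-3-aryloxy-3-arylpropanal.
4. The aldehyde comes from an Evans syn-glycolate aldol with 3,4-dibenzyloxybenzaldehyde (sets upper C2 and C3, brings ring B) and a CuI-catalysed O-arylation of the benzylic hydroxyl with retention (O1–C8a bond, brings ring A).
5. Ring order: D/F/E and B are bought, ring A is attached as an aryl ether, ring C is formed last.

Key step: step 13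

Assumption: the SMILES is read as a (4β→8) dimer (upper unit, rings A/C/B: 2R,3R,4R; lower unit, rings D/F/E: 2R,3S) acylated at the lower 3-O; (S)-4-benzyloxazolidin-2-one and benzyloxyacetyl chloride are taken as additional commercial starting materials.

**Route**

Step 1
Reactants: 1 (+)-catechin
Product: 2 5,7,3',4'-tetra-O-benzyl-(+)-catechin, i.e. (2R,3S)-5,7-bis(benzyloxy)-2-[3,4-bis(benzyloxy)phenyl]chroman-3-ol
Conditions: BnBr (4.4 equiv), K2CO3, DMF, 0 °C → rt
Reagents that add atoms: benzyl bromide, BrCc1ccccc1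
Why: Williamson etherification in which carbonate ionises only the four phenols, so they are O-benzylated while the aliphatic 3-hydroxyl stays free and no stereocentre is touched.

Step 2
Reactants: 2 5,7,3',4'-tetra-O-benzyl-(+)-catechin
Product: 3 8-bromo-5,7,3',4'-tetra-O-benzyl-(+)-catechin
Conditions: NBS (1.0 equiv), CH2Cl2, −78 °C → rt
Reagents that add atoms: N-bromosuccinimide, O=C1CCC(=O)N1Br
Why: Electrophilic aromatic bromination, which in 5,7-di-O-benzyl flavan-3-ols prefers C8 (ortho to O1 and 7-OBn, para to 5-OBn) over C6, and one equivalent at low temperature should stop at the monobromide.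

Step 3
Reactants: 3 8-bromo-5,7,3',4'-tetra-O-benzyl-(+)-catechin
Product: 4 8-bromo-3-O-(tert-butyldimethylsilyl)-5,7,3',4'-tetra-O-benzyl-(+)-catechin
Conditions: TBSCl, imidazole, DMF, rt
Reagents that add atoms: tert-butyldimethylsilyl chloride, CC(C)(C)[Si](C)(C)Cl
Why: Imidazole-promoted silylation of the only free hydroxyl gives a group that tolerates the organolithium and the Lewis acid and can later be removed by fluoride in the presence of benzyl ethers.

Step 4
Reactants: 5 5-bromoresorcinol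
Product: 6 1-bromo-3,5-bis(benzyloxy)benzene
Conditions: BnBr (2.2 equiv), K2CO3, DMF, rt
Reagents that add atoms: benzyl bromide, BrCc1ccccc1
Why: Williamson etherification of both phenols gives the ring A precursor with its two oxygens in the form needed in the target after hydrogenolysis.

Step 5
Reactants: 7 (S)-4-benzyloxazolidin-2-one; 8 benzyloxyacetyl chloride
Product: 10 (S)-4-benzyl-3-[(benzyloxy)acetyl]oxazolidin-2-one, via N-lithio oxazolidinone 9 (not isolated)
Conditions: n-BuLi, THF, −78 °C; then 8, −78 → 0 °C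
Reagents that add atoms: none
Why: N-acylation of the lithiated oxazolidinone by the acid chloride is the standard way to load a glycolate unit on the auxiliary and does not touch its stereocentre.

Step 6
Reactants: 10 (S)-4-benzyl-3-[(benzyloxy)acetyl]oxazolidin-2-one; 11 3,4-dibenzyloxybenzaldehyde
Product: 13 (S)-4-benzyl-3-[(2S,3R)-2-(benzyloxy)-3-[3,4-bis(benzyloxy)phenyl]-3-hydroxypropanoyl]oxazolidin-2-one, via Z-boron enolate 12 (not isolated)
Conditions: Bu2BOTf, Et3N, CH2Cl2, −78 → 0 °C; then 11, −78 → 0 °C; pH 7 buffer, MeOH, H2O2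
Reagents that add atoms: none
Why: Evans syn-glycolate aldol in which the Z-boron enolate reacts through a Zimmerman–Traxler chair on the enolate face away from the auxiliary benzyl group, which sets the 2,3-syn pair as (2S,3R) (the future upper C3 and C2) and leaves the benzylic hydroxyl as the only free one.

Step 7
Reactants: 13 syn-aldol imide
Product: 14 (1R,2R)-2-(benzyloxy)-1-[3,4-bis(benzyloxy)phenyl]propane-1,3-diol
Conditions: LiBH4, MeOH (1 equiv), THF, 0 °C
Reagents that add atoms: none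
Why: Reductive cleavage of the imide by LiBH4 attacks the exocyclic carbonyl, releases the auxiliary and removes the carbonyl that would otherwise allow retro-aldol or epimerisation in the basic arylation, with both stereocentres untouched.

Step 8
Reactants: 14 diol
Product: 15 (1R,2R)-2-(benzyloxy)-1-[3,4-bis(benzyloxy)phenyl]-3-[(tert-butyldiphenylsilyl)oxy]propan-1-ol
Conditions: TBDPSCl (1.05 equiv), imidazole, CH2Cl2, 0 °C
Reagents that add atoms: tert-butyldiphenylsilyl chloride, CC(C)(C)[Si](Cl)(c1ccccc1)c1ccccc1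
Why: Sterically controlled silylation takes the primary hydroxyl and leaves the hindered benzylic one free, and the bulky silyl group is base-stable and slow to migrate.

Step 9
Reactants: 15 mono-silylated diol; 6 1-bromo-3,5-bis(benzyloxy)benzene
Product: 16 tert-butyl{[(2R,3R)-2-(benzyloxy)-3-[3,5-bis(benzyloxy)phenoxy]-3-[3,4-bis(benzyloxy)phenyl]propyl]oxy}diphenylsilane
Conditions: 6 (2 equiv), CuI (20 mol %), 3,4,7,8-tetramethyl-1,10-phenanthroline (40 mol %), Cs2CO3, 4 Å MS, toluene, 110 °C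
Reagents that add atoms: none
Why: Ullmann-type copper-catalysed C–O coupling of a secondary alcohol with an aryl bromide forms the bond between the alkoxide oxygen and the arene, so the benzylic C–O bond is never broken and the future C2 keeps its configuration (retention).

Step 10
Reactants: 16 silyl-protected aryl ether
Product: 17 (2R,3R)-2-(benzyloxy)-3-[3,5-bis(benzyloxy)phenoxy]-3-[3,4-bis(benzyloxy)phenyl]propan-1-ol
Conditions: Bu4NF, THF, 0 °C → rt
Reagents that add atoms: none
Why: Fluoride cleaves the Si–O bond selectively and leaves benzyl and aryl ethers untouched.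

Step 11
Reactants: 17 primary alcohol
Product: 18 (2S,3R)-2-(benzyloxy)-3-[3,5-bis(benzyloxy)phenoxy]-3-[3,4-bis(benzyloxy)phenyl]propanal
Conditions: Dess–Martin periodinane, CH2Cl2, 0 °C → rt; used crude at once
Reagents that add atoms: none
Why: Dess–Martin oxidation stops at the aldehyde under non-basic conditions, which should avoid epimerisation of the α-benzyloxy centre and β-elimination of the aryloxide.

Step 12
Reactants: 4 8-bromo-3-O-TBS-tetra-O-benzylcatechin; 18 aldehyde
Product: 20 open-chain C4 carbinol 8-[(1RS,2R,3R)-2-(benzyloxy)-3-[3,5-bis(benzyloxy)phenoxy]-3-[3,4-bis(benzyloxy)phenyl]-1-hydroxypropyl]-3-O-TBS-5,7,3',4'-tetra-O-benzyl-(+)-catechin (both C4 epimers of the future upper unit), via 8-lithio catechin ether 19 (not isolated)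
Conditions: 4 (1.3 equiv), n-BuLi, THF, −78 °C; then 18, −78 °C; H2O quench; Et3N-deactivated silica
Reagents that add atoms: none
Why: Bromine–lithium exchange followed by 1,2-addition of the aryllithium to the aldehyde forms the C4–C8 bond, and the uncontrolled carbinol configuration is harmless because step 13 erases it.

Step 13
Reactants: 20 open-chain C4 carbinol (both epimers)
Product: 22 protected (4β→8) dimer with lower 3-O-TBS, via C4 cation 21 (not isolated)
Conditions: BF3·OEt2 (1.5 equiv), CH2Cl2 (0.005 M), −78 → −30 °C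
Reagents that add atoms: none
Why: BF3·OEt2 ionises the hydroxyl of both C4 epimers of 20 to the same planar cation 21, stabilised by O1, 5-O and 7-O of ring D, so the carbinol configuration is lost (stereoconvergence), and the tethered 3,5-dibenzyloxyphenyl ether attacks it through the carbon ortho to O1, which is also ortho and para to its two benzyloxy groups, forming C4–C4a. The closest known reaction type is the intramolecular Friedel–Crafts alkylation of 3-aryloxy-1-arylpropan-1-ols to 4-arylchromans, together with the Lewis acid C4–C8 couplings of flavan-3-ols that pass through the same kind of trioxygenated benzylic cation. Ring C closes as a six-membered ring, 6-exo-trig at C4 when 21 is drawn as its ring D quinone methide (the C4=C8 π bond stays outside the new ring) and 6-endo as seen from the arene π bond, the usual mode of chroman closure. The new C4 stereocentre is controlled by C2 and C3: in the half-chair transition state ring B is equatorial and 3-OBn axial, and ring D takes the pseudoaxial position anti to 3-OBn and away from the peri 5-OBn of the forming ring A, which should give the 3,4-trans (4β, 4R) product. The step needs this facial selectivity, ionisation at C4 rather than at the C2 benzylic aryl ether, and ring closure ahead of intermolecular attack at C6 of ring D; these are secured respectively by the C2/C3 substituents, by the far greater stability of the 2,4,6-trioxygenated cation at low temperature, and by high dilution with two equivalent, strongly activated ortho carbons.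

Step 14
Reactants: 22 protected dimer with lower 3-O-TBS
Product: 23 protected (4β→8) dimer (free lower 3-OH)
Conditions: Bu4NF, THF, rt
Reagents that add atoms: none
Why: Fluoride desilylation frees only the lower 3-hydroxyl, since every other oxygen is a benzyl ether.

Step 15
Reactants: 23 dimer with free lower 3-OH; 24 4-benzyloxybenzoic acid
Product: 25 protected (4β→8) dimer with lower 3-O-(4-benzyloxybenzoyl)
Conditions: 24 (3 equiv), DCC, DMAP, CH2Cl2, rt
Reagents that add atoms: none
Why: Steglich esterification through the DMAP-acylpyridinium acylates the hindered secondary alcohol at oxygen without touching C3, so the 3S configuration is kept.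

Step 16
Reactants: 25 fully protected ester
Product: 26 target, (2R,3S)-2-(3,4-dihydroxyphenyl)-8-[(2R,3R,4R)-2-(3,4-dihydroxyphenyl)-3,5,7-trihydroxychroman-4-yl]-5,7-dihydroxychroman-3-yl 4-hydroxybenzoate
Conditions: H2 (1 atm), Pd(OH)2/C, THF/MeOH/H2O, rt
Reagents that add atoms: none
Why: Catalytic hydrogenolysis over palladium hydroxide on carbon cleaves all ten O-benzyl groups (nine aryl ethers and the upper 3-O-benzyl ether) under neutral conditions that should spare the ester, the interflavan bond and the C2–O1 bonds.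

**Compound list**
1 | (+)-catechin | O[C@H]1Cc2c(O)cc(O)cc2O[C@@H]1c1ccc(O)c(O)c1 | starting material
2 | 5,7,3',4'-tetra-O-benzyl-(+)-catechin | O[C@H]1Cc2c(OCc3ccccc3)cc(OCc3ccccc3)cc2O[C@@H]1c1ccc(OCc2ccccc2)c(OCc2ccccc2)c1 | intermediate
3 | 8-bromo-5,7,3',4'-tetra-O-benzyl-(+)-catechin | O[C@H]1Cc2c(OCc3ccccc3)cc(OCc3ccccc3)c(Br)c2O[C@@H]1c1ccc(OCc2ccccc2)c(OCc2ccccc2)c1 | intermediate
4 | 8-bromo-3-O-TBS-5,7,3',4'-tetra-O-benzyl-(+)-catechin | CC(C)(C)[Si](C)(C)O[C@H]1Cc2c(OCc3ccccc3)cc(OCc3ccccc3)c(Br)c2O[C@@H]1c1ccc(OCc2ccccc2)c(OCc2ccccc2)c1 | intermediate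
5 | 5-bromoresorcinol | Oc1cc(O)cc(Br)c1 | starting material
6 | 1-bromo-3,5-bis(benzyloxy)benzene | Brc1cc(OCc2ccccc2)cc(OCc2ccccc2)c1 | intermediate
7 | (S)-4-benzyloxazolidin-2-one | O=C1N[C@@H](Cc2ccccc2)CO1 | starting material
8 | benzyloxyacetyl chloride | O=C(Cl)COCc1ccccc1 | starting material
9 | lithium salt of (S)-4-benzyloxazolidin-2-one (N-lithio) | [Li]N1C(=O)OC[C@@H]1Cc1ccccc1 | intermediate (not isolated)
10 | (S)-4-benzyl-3-[(benzyloxy)acetyl]oxazolidin-2-one | O=C(COCc1ccccc1)N1C(=O)OC[C@@H]1Cc1ccccc1 | intermediate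
11 | 3,4-dibenzyloxybenzaldehyde | O=Cc1ccc(OCc2ccccc2)c(OCc2ccccc2)c1 | starting material
12 | Z-dibutylboron enolate of 10 | CCCCB(CCCC)O/C(=C\OCc1ccccc1)N1C(=O)OC[C@@H]1Cc1ccccc1 | intermediate (not isolated)
13 | (S)-4-benzyl-3-[(2S,3R)-2-(benzyloxy)-3-[3,4-bis(benzyloxy)phenyl]-3-hydroxypropanoyl]oxazolidin-2-one | O=C([C@@H](OCc1ccccc1)[C@@H](c1ccc(OCc2ccccc2)c(OCc2ccccc2)c1)O)N1C(=O)OC[C@@H]1Cc1ccccc1 | intermediate
14 | (1R,2R)-2-(benzyloxy)-1-[3,4-bis(benzyloxy)phenyl]propane-1,3-diol | OC[C@@H](OCc1ccccc1)[C@@H](c1ccc(OCc2ccccc2)c(OCc2ccccc2)c1)O | intermediate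
15 | (1R,2R)-2-(benzyloxy)-1-[3,4-bis(benzyloxy)phenyl]-3-[(tert-butyldiphenylsilyl)oxy]propan-1-ol | CC(C)(C)[Si](c1ccccc1)(c1ccccc1)OC[C@@H](OCc1ccccc1)[C@@H](c1ccc(OCc2ccccc2)c(OCc2ccccc2)c1)O | intermediate
16 | tert-butyl{[(2R,3R)-2-(benzyloxy)-3-[3,5-bis(benzyloxy)phenoxy]-3-[3,4-bis(benzyloxy)phenyl]propyl]oxy}diphenylsilane | CC(C)(C)[Si](c1ccccc1)(c1ccccc1)OC[C@@H](OCc1ccccc1)[C@@H](c1ccc(OCc2ccccc2)c(OCc2ccccc2)c1)Oc1cc(OCc2ccccc2)cc(OCc2ccccc2)c1 | intermediate
17 | (2R,3R)-2-(benzyloxy)-3-[3,5-bis(benzyloxy)phenoxy]-3-[3,4-bis(benzyloxy)phenyl]propan-1-ol | OC[C@@H](OCc1ccccc1)[C@@H](c1ccc(OCc2ccccc2)c(OCc2ccccc2)c1)Oc1cc(OCc2ccccc2)cc(OCc2ccccc2)c1 | intermediate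
18 | (2S,3R)-2-(benzyloxy)-3-[3,5-bis(benzyloxy)phenoxy]-3-[3,4-bis(benzyloxy)phenyl]propanal | O=C[C@@H](OCc1ccccc1)[C@@H](c1ccc(OCc2ccccc2)c(OCc2ccccc2)c1)Oc1cc(OCc2ccccc2)cc(OCc2ccccc2)c1 | intermediate
19 | 8-lithio-3-O-TBS-5,7,3',4'-tetra-O-benzyl-(+)-catechin | CC(C)(C)[Si](C)(C)O[C@H]1Cc2c(OCc3ccccc3)cc(OCc3ccccc3)c([Li])c2O[C@@H]1c1ccc(OCc2ccccc2)c(OCc2ccccc2)c1 | intermediate (not isolated)
20 | open-chain C4 carbinol on C8 of protected catechin, both C4 epimers | CC(C)(C)[Si](C)(C)O[C@H]1Cc2c(OCc3ccccc3)cc(OCc3ccccc3)c(C(O)[C@@H](OCc3ccccc3)[C@@H](c3ccc(OCc4ccccc4)c(OCc4ccccc4)c3)Oc3cc(OCc4ccccc4)cc(OCc4ccccc4)c3)c2O[C@@H]1c1ccc(OCc2ccccc2)c(OCc2ccccc2)c1 | intermediate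
21 | C4 benzylic cation stabilised by ring D | CC(C)(C)[Si](C)(C)O[C@H]1Cc2c(OCc3ccccc3)cc(OCc3ccccc3)c([CH+][C@@H](OCc3ccccc3)[C@@H](c3ccc(OCc4ccccc4)c(OCc4ccccc4)c3)Oc3cc(OCc4ccccc4)cc(OCc4ccccc4)c3)c2O[C@@H]1c1ccc(OCc2ccccc2)c(OCc2ccccc2)c1 | intermediate (not isolated)
22 | protected (4β→8) dimer with lower 3-O-TBS | CC(C)(C)[Si](C)(C)O[C@H]1Cc2c(OCc3ccccc3)cc(OCc3ccccc3)c([C@H]3c4c(OCc5ccccc5)cc(OCc5ccccc5)cc4O[C@H](c4ccc(OCc5ccccc5)c(OCc5ccccc5)c4)[C@@H]3OCc3ccccc3)c2O[C@@H]1c1ccc(OCc2ccccc2)c(OCc2ccccc2)c1 | intermediate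
23 | protected (4β→8) dimer with free lower 3-OH | O[C@H]1Cc2c(OCc3ccccc3)cc(OCc3ccccc3)c([C@H]3c4c(OCc5ccccc5)cc(OCc5ccccc5)cc4O[C@H](c4ccc(OCc5ccccc5)c(OCc5ccccc5)c4)[C@@H]3OCc3ccccc3)c2O[C@@H]1c1ccc(OCc2ccccc2)c(OCc2ccccc2)c1 | intermediate
24 | 4-benzyloxybenzoic acid | O=C(O)c1ccc(OCc2ccccc2)cc1 | starting material
25 | deca-O-benzyl ester: protected dimer with lower 3-O-(4-benzyloxybenzoyl) | O=C(O[C@H]1Cc2c(OCc3ccccc3)cc(OCc3ccccc3)c([C@H]3c4c(OCc5ccccc5)cc(OCc5ccccc5)cc4O[C@H](c4ccc(OCc5ccccc5)c(OCc5ccccc5)c4)[C@@H]3OCc3ccccc3)c2O[C@@H]1c1ccc(OCc2ccccc2)c(OCc2ccccc2)c1)c1ccc(OCc2ccccc2)cc1 | intermediate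
26 | CNP0288594.1 | O=C(O[C@H]1Cc2c(O)cc(O)c([C@H]3c4c(O)cc(O)cc4O[C@H](c4ccc(O)c(O)c4)[C@@H]3O)c2O[C@@H]1c1ccc(O)c(O)c1)c1ccc(O)cc1 | target

**Step count and risks**
Total step count: 16. Longest linear sequence: 12 steps (steps 5–11, then 12–16).

Most likely to fail:

1. Step 13. The planar C4 cation may be attacked with poor facial discrimination, may lose the C3 proton to an enol ether, or may alkylate C6 of ring D of a second molecule before ring C closes. Fallback: reverse the order in which the two bonds at C4 are made, so that the stereodetermining attack takes place on a cyclic cation. It sets out from aldehyde 18 and from alcohol 2 and comes back at 22. Alcohol 2 is silylated (TBSCl, imidazole, DMF) to 3-O-TBS-5,7,3',4'-tetra-O-benzyl-(+)-catechin F1, a C8 nucleophile. Aldehyde 18 is cyclised with SnCl4 in CH2Cl2 at −78 °C; chelation of the aldehyde and its α-benzyloxy group activates it for intramolecular Friedel–Crafts hydroxyalkylation by the same ortho carbon, giving the protected flavan-3,4-diol 3-O-benzyl-5,7,3',4'-tetra-O-benzyl-epicatechin-4-ol F2 (either C4 epimer). F2 and an excess of F1 are then treated with TMSOTf in CH2Cl2 at −78 °C. This is the established Lewis acid 4→8 coupling of C4-oxygenated flavan-3-ols, in which C8 of F1 adds to the ring C cation anti to the axial 3-benzyloxy group, and it should deliver 22.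

2. Step 9. C–O bond formation at the hindered benzylic alkoxide may be slow, so that hydrodebromination of 6 or silyl migration to the secondary oxygen competes. Fallback: make the aryl ether by substitution with inversion instead of by arylation with retention. It sets out from 15 and comes back at 16. Alcohol 15 is oxidised (Dess–Martin periodinane) to (R)-2-(benzyloxy)-1-[3,4-bis(benzyloxy)phenyl]-3-[(tert-butyldiphenylsilyl)oxy]propan-1-one F3. Chelation-controlled reduction with Zn(BH4)2 in Et2O at −20 °C should give the anti alcohol (1S,2R)-2-(benzyloxy)-1-[3,4-bis(benzyloxy)phenyl]-3-[(tert-butyldiphenylsilyl)oxy]propan-1-ol F4. A Mitsunobu reaction of F4 with commercial 3,5-bis(benzyloxy)phenol (Oc1cc(OCc2ccccc2)cc(OCc2ccccc2)c1; PPh3, diisopropyl azodicarboxylate, toluene, 0 °C) inverts the benzylic carbon and gives 16.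

3. Step 12. The hindered aryllithium may deprotonate the α-benzyloxy aldehyde instead of adding to it, leading to epimerisation at the future C3 or β-elimination of the aryloxide. Fallback: acylate the aryllithium with a less enolisable electrophile and reduce afterwards. It sets out from 17 and comes back at 20. Alcohol 17 is oxidised (TEMPO, PhI(OAc)2, MeCN/H2O) to (2S,3R)-2-(benzyloxy)-3-[3,5-bis(benzyloxy)phenoxy]-3-[3,4-bis(benzyloxy)phenyl]propanoic acid F5. Coupling with MeNHOMe·HCl (EDC·HCl, i-Pr2NEt, CH2Cl2) gives the N-methoxy-N-methylamide F6. Aryllithium 19 is added to F6 at −78 °C, where the chelated tetrahedral adduct is stable until work-up, to give the 8-acyl catechin ketone F7. Reduction of F7 with NaBH4 in THF/MeOH gives 20 as an epimer mixture, which is all the key step needs.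

Further compounds
F1 | step 13 | 3-O-TBS-5,7,3',4'-tetra-O-benzyl-(+)-catechin | CC(C)(C)[Si](C)(C)O[C@H]1Cc2c(OCc3ccccc3)cc(OCc3ccccc3)cc2O[C@@H]1c1ccc(OCc2ccccc2)c(OCc2ccccc2)c1
F2 | step 13 | (2R,3R)-3,5,7-tris(benzyloxy)-2-[3,4-bis(benzyloxy)phenyl]chroman-4-ol (C4 epimers) | OC1c2c(OCc3ccccc3)cc(OCc3ccccc3)cc2O[C@H](c2ccc(OCc3ccccc3)c(OCc3ccccc3)c2)[C@@H]1OCc1ccccc1
F3 | step 9 | (R)-2-(benzyloxy)-1-[3,4-bis(benzyloxy)phenyl]-3-[(tert-butyldiphenylsilyl)oxy]propan-1-one | CC(C)(C)[Si](c1ccccc1)(c1ccccc1)OC[C@@H](OCc1ccccc1)C(=O)c1ccc(OCc2ccccc2)c(OCc2ccccc2)c1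
F4 | step 9 | (1S,2R)-2-(benzyloxy)-1-[3,4-bis(benzyloxy)phenyl]-3-[(tert-butyldiphenylsilyl)oxy]propan-1-ol | CC(C)(C)[Si](c1ccccc1)(c1ccccc1)OC[C@@H](OCc1ccccc1)[C@H](c1ccc(OCc2ccccc2)c(OCc2ccccc2)c1)O
F5 | step 12 | (2S,3R)-2-(benzyloxy)-3-[3,5-bis(benzyloxy)phenoxy]-3-[3,4-bis(benzyloxy)phenyl]propanoic acid | O=C(O)[C@@H](OCc1ccccc1)[C@@H](c1ccc(OCc2ccccc2)c(OCc2ccccc2)c1)Oc1cc(OCc2ccccc2)cc(OCc2ccccc2)c1
F6 | step 12 | (2S,3R)-2-(benzyloxy)-3-[3,5-bis(benzyloxy)phenoxy]-3-[3,4-bis(benzyloxy)phenyl]-N-methoxy-N-methylpropanamide | CON(C)C(=O)[C@@H](OCc1ccccc1)[C@@H](c1ccc(OCc2ccccc2)c(OCc2ccccc2)c1)Oc1cc(OCc2ccccc2)cc(OCc2ccccc2)c1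
F7 | step 12 | (2S,3R)-2-(benzyloxy)-3-[3,5-bis(benzyloxy)phenoxy]-3-[3,4-bis(benzyloxy)phenyl]-1-[3-O-TBS-5,7,3',4'-tetra-O-benzylcatechin-8-yl]propan-1-one | CC(C)(C)[Si](C)(C)O[C@H]1Cc2c(OCc3ccccc3)cc(OCc3ccccc3)c(C(=O)[C@@H](OCc3ccccc3)[C@@H](c3ccc(OCc4ccccc4)c(OCc4ccccc4)c3)Oc3cc(OCc4ccccc4)cc(OCc4ccccc4)c3)c2O[C@@H]1c1ccc(OCc2ccccc2)c(OCc2ccccc2)c1
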